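**Compound numbers used throughout**

1 furfurylamine; 2 4-chlorobutanoyl chloride; 3 open-chain chloroamide (not isolated); 4 N-furfuryl lactam; 5 acetylfuran precursor; 6 open-chain triketone (not isolated); 7 cyclic aldol adduct (not isolated); 8 bromine-free catechol; 9 target. Full names and SMILES are in the compound list.

## Analysis of the target

Target 9 is a hexasubstituted benzene ring joined through one benzylic CH2 to the nitrogen of a pyrrolidin-2-one ring. It has no stereocenter, so the synthesis is purely a problem of substitution pattern. With the arene numbered C1 (CH2N), C2 (Br), C3 (OH), C4 (OH), C5 (Br), C6 (Br), every ring position is occupied and the two hydroxyls sit on adjacent carbons. The free catechol is easily oxidized to an o-quinone by air under base or by excess halogen. The benzylic C–N bond is para to the C4 hydroxyl and can be lost by quinone-methide ionization or by ipso attack at C1, and the lactam tolerates dilute acid or base but not prolonged strong hydrolysis. The difficulty is to assemble six substituents in a fixed order in few steps and without a chain of protecting-group operations. One helpful feature is that the three bromines occupy exactly the positions that are ortho or para to a hydroxyl in the bromine-free catechol 8, so they can be introduced last with no regiochemical choice. The feature on which the strategy rests is that 8 (oxygen on C3 and C4, CH2N on C1) is a constitutional isomer, C11H13NO3, of furan 5. In that mapping the acetyl methyl carbon of 5 becomes C2, the acetyl carbonyl carbon C3, the adjacent furan alpha carbon C4, the two beta carbons C5 and C6, and the alpha carbon bearing CH2N becomes C1.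

## Retrosynthetic reasoning

9 to 8. The three C–Br bonds at C2, C5 and C6 are cut first. These are the only unsubstituted positions of 8 and each is activated by a hydroxyl, so the forward step is an exhaustive electrophilic bromination that can give only one constitution. Placing it last means that no earlier step has to tolerate aryl bromides. The forward reaction must brominate carbon three times without oxidizing the catechol and without ipso attack at C1.

8 to 5. The ring bond C1–C2 is cut and the C4 oxygen is reconnected to C1, which turns the benzene ring into the furan ring of 5. C1–C2 is the right bond because it joins the carbon that carries the side chain to an unsubstituted CH, which in the open-chain form 6 are a ketone carbon and a methyl carbon, an aldol pair. Both catechol oxygens are then present from the start, one as the acetyl oxygen and one as the ring oxygen, and no protecting group is needed. Because 5 and 8 are isomers, no oxidant or reductant is needed either. The forward reaction has to open a deactivated acylfuran hydrolytically to 6, close the six-membered ring from the methyl carbon to give 7, and dehydrate and enolize to the arene. This is the step in which the risk of the route is concentrated.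

5 to 4. The bond between the furan alpha carbon and the acetyl carbon is cut. In 4 the side chain blocks one alpha position, so Friedel–Crafts acetylation can only go to the other. The reverse order, attaching the lactam-bearing carbon to a furan that already carries the acetyl group, was not chosen. The acyl group deactivates the ring toward an N-acyliminium electrophile, and the enol of the ketone would compete for it.

4 to 1 and 2. The lactam is cut at its N–C(=O) bond and at its ring N–CH2 bond, which leads through chloroamide 3 to a primary amine and a bifunctional four-carbon electrophile. The furfuryl C–N bond is bought with 1 and not made, which avoids halomethylfuran electrophiles, a class that is unstable. The forward reaction is an N-acylation followed by an intramolecular N-alkylation.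

## Alternatives that were turned down

Alternative 1: The arene is cut at C1–C2 and C5–C6 into a four-carbon diene, 2,5-dibromo-3,4-dimethoxythiophene 1,1-dioxide A2, and a two-carbon bromoalkyne, 1-(3-bromoprop-2-yn-1-yl)pyrrolidin-2-one A3. In the forward key step A2 would add through its two bromine-bearing carbons to the triple bond of A3, and the bridged adduct would lose its SO2 bridge to give 1-(2,3,6-tribromo-4,5-dimethoxybenzyl)pyrrolidin-2-one A1. Ether cleavage would then give 9. In its favour, the route is convergent, A2 is symmetric so the cycloaddition has no regiochemical issue, and all three bromines are fixed before the ring exists. The reaction class (cycloaddition of thiophene dioxides with loss of the sulfonyl bridge) is also established, which is more than can be said for the chosen key step. Against it, A2 is a fully substituted dioxide that must be made by oxidizing an electron-poor thiophene at sulfur, and such dienes tend to dimerize. Both partners are electron-poor and hindered, and the two new bonds are each formed next to a bromine in a ring that ends up hexasubstituted, so high temperatures would be needed at which a 1-bromoalkyne is fragile. The sequence needs about six or seven steps, including a protecting-group removal. The regiochemical certainty it offers is redundant here, because bromination of 8 is already unambiguous. The chosen strategy offers four steps and no protecting groups in exchange for a less precedented ring formation.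

Alternative 2: The ring is cut at C3–C4, between the two oxygen-bearing carbons, which leads to dimethyl 3-[(2-oxopyrrolidin-1-yl)methyl]hexanedioate A5. In the forward key step an acyloin condensation with Na/Me3SiCl would couple the two ester carbonyls to give the enediol bis(silyl ether) 1-{[3,4-bis(trimethylsilyloxy)cyclohex-3-en-1-yl]methyl}pyrrolidin-2-one A4. In its favour, acyloin closure of six-membered rings is classical, and on the certainty of ring closure this alternative is stronger than the chosen route. Against it, A4 is at the cyclohexane oxidation level, so it must be oxidized to the dione and then dehydrogenated twice more before the level of 8 is reached. The lactam carbonyl would also have to survive dissolving sodium in the presence of a chlorosilane. A5 itself is a branched diester that needs several steps, and a stereocenter would be made only to be destroyed. In place of that certainty the chosen strategy offers a ring closure that arrives directly at the aromatic oxidation level, because 5 and 8 are isomers, and roughly half the step count.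

Alternative 3: The ring is cut at C2–C3 and C4–C5, giving the same diester A5 and dimethyl oxalate A7. In the forward key step a double Claisen condensation under NaOMe would join the two alpha carbons of A5 to the two carbonyl carbons of A7 and give dimethyl 2,3-dioxo-5-[(2-oxopyrrolidin-1-yl)methyl]cyclohexane-1,4-dicarboxylate A6. The ester groups at C2 and C5 would later be exchanged for bromine by bromodecarboxylation after dehydrogenation and ester hydrolysis. In its favour, the condensation is robust, is driven by enolate formation and tolerates the lactam, and the carboxyl groups mark two of the three bromine positions. Its key step is clearly more reliable than the chosen one. Against it, A5 again costs several steps and one dehydrogenation is still required. Two carbons are built in only to be expelled, and C6 must be brominated by ordinary substitution anyway, which shows that the latent-bromine device gains nothing on a ring where all three positions are already activated. The total would be seven steps or more. The chosen strategy trades that reliability for atom economy and a much shorter sequence.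

Key step: step 3

Remark on the chemistry: 9 has no stereocenter. The only stereocenter on the route is the carbinol carbon of the transient adduct 7, which forms as a racemate and is destroyed in the same flask. Compounds 6 and 7 are written as keto forms, although hydrates and enols will be present in hot water.

## Route

Step 1
Reactants: 1 furan-2-ylmethanamine (furfurylamine); 2 4-chlorobutanoyl chloride
Product: 4 1-(furan-2-ylmethyl)pyrrolidin-2-one, via 4-chloro-N-(furan-2-ylmethyl)butanamide 3 (not isolated)
Conditions: 2 M aq NaOH, toluene, 0 °C; then 50% aq NaOH, Bu4NBr (5 mol %), 40 °C
Reagents that add atoms: none
Why: Schotten–Baumann N-acylation occurs at the acyl chloride far faster than at the alkyl chloride and gives 3; under phase-transfer catalysis the amide anion then displaces the primary chloride in a 5-exo-tet N-alkylation to close the lactam, and the furan ring is inert to base.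

Step 2
Reactants: 4 1-(furan-2-ylmethyl)pyrrolidin-2-one
Product: 5 1-[(5-acetylfuran-2-yl)methyl]pyrrolidin-2-one
Conditions: Ac2O, 85% H3PO4 (cat.), 60 °C
Reagents that add atoms: acetic anhydride, CC(=O)OC(C)=O
Why: Friedel–Crafts acetylation of a 2-alkylfuran goes to the free alpha position, because the side chain blocks the other alpha carbon and beta attack is much slower; the weakly basic lactam does not sequester the catalyst, and the ketone formed deactivates the ring against a second acylation.

Step 3
Reactants: 5 1-[(5-acetylfuran-2-yl)methyl]pyrrolidin-2-one
Product: 8 1-(3,4-dihydroxybenzyl)pyrrolidin-2-one, via 1-(2,5,6-trioxoheptyl)pyrrolidin-2-one 6 (not isolated), via racemic 1-[(1-hydroxy-3,4-dioxocyclohexyl)methyl]pyrrolidin-2-one 7 (not isolated)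
Conditions: 0.01 M aq H3PO4 (degassed), 0.02 M in 5, sealed vessel, Ar, 220 °C
Reagents that add atoms: none
Why: Proposed new method: in hot dilute acid the furan of 5 should be protonated on carbon, take up water at the alpha carbon remote from the acetyl group and open to triketone 6, the reverse of a Paal–Knorr furan synthesis, so that the former ring oxygen formally stays on the carbon next to the acetyl carbonyl as part of a 1,2-dione. The dione enolizes toward its methyl group, and this enol adds to the protonated ketone beside CH2N in a 6-(enolexo)-exo-trig aldol addition that forms the C1–C2 bond of the arene and closes the carbocycle as 7. Dehydration of the tertiary alcohol of 7 gives a cyclohexene-1,2-dione that is a keto tautomer of the catechol, so two enolizations deliver 8 and make the sequence irreversible; 5 and 8 are isomers, and the water taken up in the opening is returned in the dehydration. The closest known reaction types are the hydrothermal rearrangement of 5-(hydroxymethyl)furfural to benzene-1,2,4-triol and the ring expansion of 2-acylfurans to 3-hydroxypyridines with ammonia, in which the acyl carbon likewise enters the new six-membered ring. No stereocenter is present in 8; the carbinol center of 7 forms without control and is erased on dehydration. The selectivity needed is attack of the methyl carbon on the ketone beside CH2N and not attack of the CH2N carbon on either dione carbonyl, which would close a six-membered ring leading to an isomeric hydroquinone or a five-membered ring leading to a cyclopentenone. The substrate favours the wanted mode because the methyl group is the unhindered primary terminus of an easily enolized 1,2-dione, whereas the CH2N carbon is secondary and carries the lactam, so its adducts place a trisubstituted carbon next to a fully substituted carbinol carbon and should revert more readily; all aldol additions are reversible here and only aromatization is not. High dilution and exclusion of oxygen are meant to suppress intermolecular condensation of 6 and oxidation of 8.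

Step 4
Reactants: 8 1-(3,4-dihydroxybenzyl)pyrrolidin-2-one
Product: 9 1-(2,3,6-tribromo-4,5-dihydroxybenzyl)pyrrolidin-2-one
Conditions: Br2 (3.2 equiv), AcOH, 10 °C to rt
Reagents that add atoms: bromine, BrBr
Why: Electrophilic aromatic bromination: C2, C5 and C6 are the only unsubstituted ring carbons of 8 and each lies ortho or para to a hydroxyl, so exhaustive bromination can give only one constitution; acetic acid without added water or base should keep bromine acting as an electrophile at carbon and not as an oxidant of the catechol, and the lactam is inert.

## Compound list

1 | furan-2-ylmethanamine (furfurylamine) | NCc1ccco1 | starting material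
2 | 4-chlorobutanoyl chloride | O=C(Cl)CCCCl | starting material
3 | 4-chloro-N-(furan-2-ylmethyl)butanamide (formed in step 1, not isolated) | O=C(CCCCl)NCc1ccco1 | intermediate
4 | 1-(furan-2-ylmethyl)pyrrolidin-2-one | O=C1CCCN1Cc1ccco1 | intermediate
5 | 1-[(5-acetylfuran-2-yl)methyl]pyrrolidin-2-one | CC(=O)c1ccc(CN2CCCC2=O)o1 | intermediate
6 | 1-(2,5,6-trioxoheptyl)pyrrolidin-2-one (formed in step 3, not isolated) | CC(=O)C(=O)CCC(=O)CN1CCCC1=O | intermediate
7 | 1-[(1-hydroxy-3,4-dioxocyclohexyl)methyl]pyrrolidin-2-one, racemic (formed in step 3, not isolated) | O=C1CCCN1CC1(O)CCC(=O)C(=O)C1 | intermediate
8 | 1-(3,4-dihydroxybenzyl)pyrrolidin-2-one | O=C1CCCN1Cc1ccc(O)c(O)c1 | intermediate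
9 | 1-(2,3,6-tribromo-4,5-dihydroxybenzyl)pyrrolidin-2-one | O=C1CCCN1Cc1c(Br)c(O)c(O)c(Br)c1Br | target

## Step count and least certain steps

Total step count: 4 (step 1 is a one-pot sequence of two operations). Longest linear sequence: 4 steps, from 1 and 2 to 9.

Step 3 (key step, bears the label "Proposed new method:"). Three things are most likely to go wrong.
- The acylfuran may be reluctant to open, because it is deactivated toward protonation and 6 can reclose to 5. The temperature needed may then be one at which intermolecular condensation of 6 to polymeric material, hydrolytic opening of the lactam, or loss of the lactam from the benzylic position of 8 through a quinone methide takes over.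
- The aldol closure may start from the CH2N carbon instead of the methyl carbon, onto either dione carbonyl. Both of these paths also end in an irreversible dehydration, so the preference argued above is not guaranteed.
- The catechol may be oxidized if oxygen is not rigorously excluded.

The fallback uses known chemistry, sets out from 2 and comes back to the route at 8. Compound 2 is combined with commercial 3,4-dimethoxybenzylamine F1 under the conditions of step 1 (aq NaOH, toluene, 0 °C; then 50% aq NaOH, Bu4NBr, 40 °C). This should give 1-(3,4-dimethoxybenzyl)pyrrolidin-2-one F3 by way of 4-chloro-N-(3,4-dimethoxybenzyl)butanamide F2. Cleavage of both methyl ethers with BBr3 (CH2Cl2, −78 °C to rt, then MeOH) then gives 8, which enters step 4 unchanged.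

Step 4. The likely failures are oxidation of the catechol to an o-quinone by excess bromine, and ipso attack at C1 (para to the C4 hydroxyl) followed by expulsion of the side chain as an N-acyliminium fragment. The fallback sets out from 8 and comes back at 9. Compound 8 is O-methylated (MeI, K2CO3, acetone, reflux) to 1-(3,4-dimethoxybenzyl)pyrrolidin-2-one F3, the same compound that the fallback for step 3 passes through. As an aryl ether, F3 cannot form the dienone that precedes ipso loss and is not oxidized to a quinone. Exhaustive bromination (excess Br2, Fe powder cat., AcOH, 60 °C) should give 1-(2,3,6-tribromo-4,5-dimethoxybenzyl)pyrrolidin-2-one F4, which has the structure of A1. BBr3 (CH2Cl2, −78 °C to rt) then frees the catechol to give 9. If steps 3 and 4 both had to be replaced, F3 from the first fallback would be taken directly through F4 to 9.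

Step 2. The likely failures are acid-induced resinification of the electron-rich alkylfuran before acylation is complete, or sluggish acylation if the lactam ties up the acid catalyst. The fallback sets out from 4 and comes back at 5, and replaces electrophilic acylation by cross-coupling. NBS (DMF, 0 °C) brominates the free alpha position to give 1-[(5-bromofuran-2-yl)methyl]pyrrolidin-2-one F5. Stille coupling with tributyl(1-ethoxyvinyl)stannane (PdCl2(PPh3)2, toluene, 90 °C) gives 1-{[5-(1-ethoxyethenyl)furan-2-yl]methyl}pyrrolidin-2-one F6. Brief treatment with 1 M aq HCl in THF at rt hydrolyses the enol ether to 5.

## Further compounds

F1 | step 3 | (3,4-dimethoxyphenyl)methanamine (3,4-dimethoxybenzylamine) | COc1ccc(CN)cc1OC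
F2 | step 3 | 4-chloro-N-(3,4-dimethoxybenzyl)butanamide | COc1ccc(CNC(=O)CCCCl)cc1OC
F3 | step 3 | 1-(3,4-dimethoxybenzyl)pyrrolidin-2-one | COc1ccc(CN2CCCC2=O)cc1OC
F4 | step 4 | 1-(2,3,6-tribromo-4,5-dimethoxybenzyl)pyrrolidin-2-one | O=C1CCCN1Cc1c(Br)c(OC)c(OC)c(Br)c1Br
F5 | step 2 | 1-[(5-bromofuran-2-yl)methyl]pyrrolidin-2-one | O=C1CCCN1Cc1ccc(Br)o1
F6 | step 2 | 1-{[5-(1-ethoxyethenyl)furan-2-yl]methyl}pyrrolidin-2-one | CCOC(=C)c1ccc(CN2CCCC2=O)o1
A1 | alternative 1 | 1-(2,3,6-tribromo-4,5-dimethoxybenzyl)pyrrolidin-2-one | O=C1CCCN1Cc1c(Br)c(OC)c(OC)c(Br)c1Br
A2 | alternative 1 | 2,5-dibromo-3,4-dimethoxythiophene 1,1-dioxide | COC1=C(Br)S(=O)(=O)C(Br)=C1OC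
A3 | alternative 1 | 1-(3-bromoprop-2-yn-1-yl)pyrrolidin-2-one | O=C1CCCN1CC#CBr
A4 | alternative 2 | 1-{[3,4-bis(trimethylsilyloxy)cyclohex-3-en-1-yl]methyl}pyrrolidin-2-one (racemic) | C[Si](C)(C)OC1=C(O[Si](C)(C)C)CC(CN2CCCC2=O)CC1
A5 | alternative 2 | dimethyl 3-[(2-oxopyrrolidin-1-yl)methyl]hexanedioate (racemic) | COC(=O)CCC(CN1CCCC1=O)CC(=O)OC
A6 | alternative 3 | dimethyl 2,3-dioxo-5-[(2-oxopyrrolidin-1-yl)methyl]cyclohexane-1,4-dicarboxylate (mixture of stereoisomers and enol forms) | COC(=O)C1CC(CN2CCCC2=O)C(C(=O)OC)C(=O)C1=O
A7 | alternative 3 | dimethyl oxalate | COC(=O)C(=O)OC
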